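The early readings of the green and grey runs showed speed and hid the end, and the end was what I had to plan for: should the next flasks keep their charge of coupling partner, and how should their temperature run?

| setting | green | grey | birch | elm | ash |
|---|---|---|---|---|---|
| substrate | 0.20 M | 0.20 M | 0.20 M | 0.20 M | 0.20 M |
| coupling partner | 0.22 M | 0.22 M | 0.220 M | 0.220 M | 0.220 M |
| protic impurity | 0.010 M | 0.010 M | 0.0100 M | 0.0100 M | 0.0100 M |
| catalyst | 0.35 mM | 1.4 mM | 0.70 mM | 0.70 mM | 0.70 mM |
| temperature | 0 °C | 12 °C | 20 °C | 5 °C |  |
| remark | run made earlier | run made earlier |  |  | at 5 °C until 1.5 min, from then on at 20 °C |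
| time |  |  | 8.0 min | 8.0 min | 8.0 min |

| green: time / min | green: product / % | grey: time / min | grey: product / % |
|---|---|---|---|
| 1.33 | 32.6 | 1.33 | 78.5 |
| 4.00 | 58.7 | 2.50 | 84.8 |
| 8.00 | 74.9 | 4.00 | 86.9 |
| 10.0 | 77.8 | 5.00 | 88.6 |
| 15.0 | 83.1 | 6.00 | 88.5 |
| 20.0 | 87.2 | 8.00 | 89.2 |

(standard deviation of a reading: 0.5 percentage points)

- the earlier runs were read with a standard deviation of 0.5 percentage points
- steps thought possible: substrate + coupling partner + catalyst <-> product + catalyst; coupling partner + protic impurity -> quenched reagent

- the flask that comes out highest in amount of product, in percent of the substrate charged, or "all alike" when all lie within 1.5 percentage points (birch / elm / ash / all alike)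
- product at the end, in percent of the substrate charged, birch
- product at the end, in percent of the substrate charged, elm
- product at the end, in percent of the substrate charged, ash

At 1.33 min the green run held 32.6% of product and the grey run 78.5%. But grey then slowed, and its readings at 6.00 min and 8.00 min, 88.5% and 89.2%, lay 0.7 percentage points apart with a scatter of 0.5 points.

I reckoned with the quench as finished. The protic impurity takes its own amount of coupling partner, so c(coupling partner) − c(protic impurity) leaves 0.210 M free, and against 0.20 M of substrate that gives 105%. This room, the free coupling partner divided by the substrate charged, is the product that the coupling partner can pay for. Free coupling partner is more than the substrate, so substrate is the limiting reagent. Grey's 89.2% lies below the room, so I read its halt as a balance and not a shortage. I therefore kept the charge of coupling partner and let the three new flasks, each with 0.70 mM of catalyst, differ in temperature: birch at 20 °C, elm at 5 °C, and ash going from 5 °C to 20 °C at 1.5 min.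

The forecast put birch at 84.8% (82.5% to 87%), ash at 84.8% (82.5% to 87%) and elm at 88% (85.5% to 90.5%), and it named elm: "Elm is slower, reaching about 88%, but still highest".

The flasks gave birch 85.9%, elm 87.0% and ash 85.8%, a spread of 1.2 points under the margin of 1.5 points, so the answer is all alike.

    substrate + coupling partner + catalyst ⇌ product + catalyst, rate k1*[substrate]*[coupling partner]*[catalyst] forward; the back reaction follows from the equilibrium constant (K = 160 /M, k = 250 /M²/s, Ea = 38.0 kJ/mol, ΔH = −33.0 kJ/mol)
    coupling partner + protic impurity → quenched reagent (k = 2.20 /M/s, Ea = 41.0 kJ/mol)
    (constants at 20 °C)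

Elm was still moving at 8.00 min: left until 80.0 min, it stood at 90.6%. In elm at 8.00 min, the room less the product leaves 16.4% of the coupling partner charge beside 13.0% of the substrate. For a further flask like birch, charged with 0.055 M of coupling partner, I reckoned, with the quench as finished, 0.0450 M free, a room of 22.5%, and that flask held 21.7% of product at 8.00 min.

The data are calculated for an exercise; scatter was added.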